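## Analysis of the target

The target 18 is a diaryl ether of two benzene rings and has no stereocenter. Ring A is numbered from the carbon on the ether oxygen (C1); it bears the hydroxyl at C4, bromine at C2, C3 and C5, and hydrogen only at C6. Ring B is numbered from its ether carbon (C1'); it is a fully substituted hydroquinone with hydroxyls at C2' and C5' and bromine at C3', C4' and C6'.

The sensitive groups are the hydroquinone and the six aryl bromides. The hydroquinone is easily oxidised to a quinone in which the aryloxy group becomes a leaving group. The bromides rule out organolithium and low-valent metal chemistry once they are in place.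

The ether oxygen is flanked by C2'–OH and C6'–Br on ring B and by C2–Br on ring A, so a late coupling of two brominated rings would be hindered. The second difficulty is regiochemical. Five bromines sit ortho to a free hydroxyl and are open to electrophilic substitution, but C2 of ring A is meta to the C4 hydroxyl and is activated only by the ether oxygen.

The strategy rests on ring B. The chain C2'–C3'–C4'–C5', with oxygen on both ends, has the skeleton and oxidation pattern of succinic anhydride. The remaining pair C1'/C6' corresponds to the two alkyne carbons of a 3-aryloxypropiolate, whose ester carbon is later exchanged for the C6' bromine.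

## Retrosynthetic reasoning

**18 from 17.** The last two bromines are removed first: C6'–Br on ring B and C3–Br on ring A. Both carbons are ortho to a free hydroxyl, so the forward step is a mild electrophilic bromination. At C6' the electrophile replaces a carboxyl group by ipso attack and decarboxylation. The ester carbon of the ynoate thus leaves in the same operation that completes ring A. C6 of ring A is meta to the hydroxyl and should stay C–H.

**17 from 16.** Two O–CH3 bonds are cut, the ring A methyl ether and the methyl ester. One Lewis-acid dealkylation should cleave both by attack on the methyl carbons, which is indifferent to the crowding at the ester carbonyl. The free C4 hydroxyl is needed to direct the last ring A bromine to C3, and the free acid is needed for ipso substitution.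

**16 from 15.** Four C–Br bonds are cut: C3' and C4' on the hydroquinone, C5 of ring A (ortho to methoxy), and C2 of ring A, which is traced back to a C–Si bond. Direct bromination at C2 of a 4-aryloxyphenol would have to take place meta to the hydroxyl, on a ring already carrying two bromines, and could not be told apart from attack at C6. Ipso substitution of silicon is specific to the carbon that carries it. This bromination stands before the dealkylation because an aryl–silicon bond would not survive the boron Lewis acid.

**15 from 14.** Only the oxidation level changes. The quinone is the direct outcome of the ring-forming step; reduction gives the hydroquinone, whose hydroxyls activate C3' and C4'.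

**14 from 10 and 12 (through 13).** The C1'–C2' and C5'–C6' bonds are cut. This takes ring B apart into a four-carbon diene carrying both oxygens (12) and a two-carbon alkyne carrying the ether oxygen and the carboxyl (10). No other cut of ring B delivers the para oxygens, the ether link and a handle for the C6' bromine from two simple pieces. The hindered C–O bond is never formed on a crowded arene: it is already present in 10. The forward reaction has to be a cycloaddition followed by opening of the oxygen bridge of 13.

**12 from 11.** Two O–Si bonds are cut; the diene is the bis-silyl enol form of the anhydride 11.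

**10 from 6 and 7 (through 8 and 9).** The alkyne–carbonyl bond is cut. The forward step acylates the acetylide 9 with 7. Acetylide 9 arises from 6 by elimination to 8 and chlorine–lithium exchange. This order is the reason the C2 placeholder is silicon and not bromine: an aryl bromide would not survive the organolithium base.

**6 from 3 and 4 (through 5).** The vinyl C–O bond is cut; the phenol 3 adds to the two-carbon unit of 4.

**3 from 1 (through 2).** The C2–Si bond is cut. The silyl group is delivered from oxygen to carbon, so the bromine of commercial 1 fixes its position.

## Alternatives that were turned down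

**Alternative 1:** Ring A is disconnected by a Robinson annulation that leaves the ether oxygen on the α-carbon of an aldehyde.
- Forward key step: the aryloxyacetaldehyde A2 and the enone A3 are joined under secondary-amine catalysis by Michael addition (C4–C5) and aldol condensation (C2–C3). This gives the racemic cyclohexenone A1, which must then be dehydrogenated to the phenol, brominated and demethylated.
- For it: ring B arrives with all three bromines and both oxygens, the hindered C–O bond is made by a simple alkylation, the reagents are cheap, and the annulation is a well-understood reaction class. On precedent for the key step it is stronger than the chosen route.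
- Against it: A1 is one oxidation level below the arene and contains a stereocenter that is made only to be destroyed. Halogenation of the enone reaches the two carbons next to the carbonyl, which become the positions ortho to the hydroxyl, but not C2 next to the ether oxygen. A ring assembled from A3 cannot carry a placeholder there without a different enone. Alkylation of a phenol with two ortho substituents to reach A2 is also slow.
- Comparison: step counts are similar. The chosen strategy offers a ring A that is bought as an arene with its substitution fixed before the key step.

**Alternative 2:** Ring A is disconnected by a Dötz benzannulation in which the ether oxygen is the heteroatom of a Fischer carbene.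
- Forward key step: heating the zerovalent chromium carbene complex A5, (CO)5Cr=C(OAr)CH=CH2, with the silylalkyne A6 forms C4–C5, C6–C1 and C1–C2 (phenol numbering). This gives the 4-aryloxyphenol A4 with silicon next to the new hydroxyl.
- For it: it delivers exactly the para relationship of hydroxyl and ether oxygen, forms three bonds at once, and its regiochemistry with terminal alkynes is dependable. As a reaction class it is better precedented than the chosen key step.
- Against it: aryloxy carbene complexes are much less accessible and less robust than alkoxy complexes, and chromium is used stoichiometrically. A4 contains no bromine, so all six must be placed afterwards on two rings that compete. The silyl group ends up ortho to the hydroxyl, where bromination is easy anyway, so the meta bromine at C2 remains unsolved.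
- Comparison: convergence is equal. The chosen strategy offers a metal-free ring construction and a defined site for every ring A bromine.

**Alternative 3:** Ring B is disconnected by a Moore rearrangement.
- Forward key step: heating the 4-hydroxy-4-vinylcyclobutenone A8, made by addition of a vinyl organometallic to the cyclobutenedione A9, opens the four-membered ring to a dienylketene. Electrocyclisation forms C4'–C5' and gives the hydroquinone A7.
- For it: the rearrangement is reliable and regiodefined. A7 has C3', C4' and C6' as C–H, all activated by the hydroxyls, so ring B needs neither an ester cleavage nor a decarboxylation. On ring B it is stronger than the chosen route on both counts.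
- Against it: A9 needs several steps from a squarate-type precursor (removal of one oxygen, aryloxy exchange), against one step for diene 12. The cyclobutenones are sensitive. Ring A is a plain 4-methoxyphenoxy group, so the C2 bromine problem returns unless the same silyl placeholder is added.
- Comparison: the chosen strategy offers the shortest access to the four-carbon unit and removes the extra carboxyl in the same step that finishes the bromination. It pays with a dienophile class that is untested.

Key step: step 5

Remark on the chemistry (assumption): cycloadduct 13 is taken to persist in its silylated, bridged form under anhydrous, acid-free conditions and to collapse to quinone 14 only on acidic work-up. The conditions of step 5 are chosen on that basis.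

## Route

Step 1
Reactants: 1 2-bromo-4-methoxyphenol
Product: 3 4-methoxy-2-(trimethylsilyl)phenol, via silyl ether 2 (not isolated)
Conditions: (Me3Si)2NH, 80 °C, then evaporation; n-BuLi, THF, −78 → 20 °C; aq NH4Cl
Reagents that add atoms: hexamethyldisilazane, C[Si](C)(C)N[Si](C)(C)C
Why: O-Silylation is followed by bromine–lithium exchange at C2, which triggers migration of the silyl group from oxygen to the lithiated carbon (anionic 1,3-silyl shift, retro-Brook rearrangement), driven by formation of the phenoxide. This is the standard route to 2-silylphenols; no stereocenter is formed.

Step 2
Reactants: 3 4-methoxy-2-(trimethylsilyl)phenol; 4 trichloroethylene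
Product: 6 (E)-1,2-dichlorovinyl 4-methoxy-2-(trimethylsilyl)phenyl ether, via dichloroacetylene 5 (not isolated)
Conditions: K2CO3, DMF, 70 °C
Reagents that add atoms: none
Why: Carbonate dehydrochlorinates 4 to 5 and the phenoxide of 3 adds to it; anti addition with protonation trans to oxygen gives the (E)-dichlorovinyl ether, the established outcome for phenols and trichloroethylene. The aryl–silicon bond is inert to carbonate in DMF.

Step 3
Reactants: 6 (E)-1,2-dichlorovinyl 4-methoxy-2-(trimethylsilyl)phenyl ether; 7 methyl chloroformate
Product: 10 methyl 3-[4-methoxy-2-(trimethylsilyl)phenoxy]prop-2-ynoate, via chloroalkynyl ether 8 (not isolated), via lithium acetylide 9 (not isolated)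
Conditions: n-BuLi (2.2 equiv), THF, −78 → −40 °C; then cannulation into 7 (excess), THF, −78 °C
Reagents that add atoms: none
Why: n-BuLi removes the vinyl proton with loss of chloride to give 8, and chlorine–lithium exchange with the second equivalent gives 9 (standard ynol ether protocol). Inverse addition to excess 7 acylates the acetylide and keeps the electrophilic product away from unreacted nucleophile; the arylsilane is untouched at −78 °C.

Step 4
Reactants: 11 succinic anhydride
Product: 12 2,5-bis(trimethylsilyloxy)furan
Conditions: Me3SiCl, Et3N, ZnCl2 (cat.), MeCN, 20 °C; distillation
Reagents that add atoms: chlorotrimethylsilane, C[Si](C)(C)Cl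
Why: Double O-silylation of the bis-enol form of the anhydride, with ZnCl2 assisting enolisation, is the known preparation of this diene. It is distilled and used at once because moisture hydrolyses it.

Step 5
Reactants: 10 methyl 3-[4-methoxy-2-(trimethylsilyl)phenoxy]prop-2-ynoate; 12 2,5-bis(trimethylsilyloxy)furan
Product: 14 methyl 2-[4-methoxy-2-(trimethylsilyl)phenoxy]-3,6-dioxocyclohexa-1,4-diene-1-carboxylate, via oxanorbornadiene cycloadduct 13 (not isolated)
Conditions: 12 (1.3 equiv), PhMe, 90 °C, sealed tube, anhydrous and acid-free; then 1 M HCl, THF, 0 °C
Reagents that add atoms: none
Why: Proposed new method: the bis(silyl ketene acetal) diene 12 should add to ynoate 10 across furan C2 and C5 in a thermal (4+2) cycloaddition to give the 1,4-bis(silyloxy)-7-oxanorbornadiene 13, the closest known reaction type being the Diels–Alder addition of 2,5-bis(trimethylsilyloxy)furans to acetylenic esters such as propiolates and acetylenedicarboxylates, which has not been shown for a donor-substituted 3-aryloxy ynoate. On work-up the bridge C–O bond is broken with help from the lone pair of a bridgehead silyloxy oxygen, and the bridging oxygen departs with both silyl groups as hexamethyldisiloxane, which turns C2' and C5' into the quinone carbonyls. Ring B is closed by intermolecular cycloaddition, both new σ-bonds (C1'–C2' and C5'–C6') forming in one step, with the aryloxy group placed at C1' and the ester at C6'. No stereocenter is set, since the two bridgehead centers of racemic 13 vanish on bridge opening. The diene is symmetrical, so no orientational selectivity is needed; the step needs rate and chemoselectivity. The ester keeps the alkyne LUMO within reach of this very electron-rich diene although the aryloxy oxygen raises it, and the ortho-silyl group lies away from the triple bond. Anhydrous, acid-free conditions keep 12 from desilylating and keep the product masked as 13, so that the reactive C3'=C4' bond of free 14 is not exposed to the diene; the acidic work-up destroys surplus 12 as it unmasks 14.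

Step 6
Reactants: 14 methyl 2-[4-methoxy-2-(trimethylsilyl)phenoxy]-3,6-dioxocyclohexa-1,4-diene-1-carboxylate
Product: 15 methyl 3,6-dihydroxy-2-[4-methoxy-2-(trimethylsilyl)phenoxy]benzoate
Conditions: Na2S2O4, EtOAc–H2O, 20 °C
Reagents that add atoms: none
Why: Two-electron reduction of a p-quinone by dithionite in a two-phase system is general and leaves the ester, the arylsilane and the diaryl ether untouched. It makes ring B a hydroquinone that is activated for substitution.

Step 7
Reactants: 15 methyl 3,6-dihydroxy-2-[4-methoxy-2-(trimethylsilyl)phenoxy]benzoate
Product: 16 methyl 4,5-dibromo-2-(2,5-dibromo-4-methoxyphenoxy)-3,6-dihydroxybenzoate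
Conditions: Br2 (4.1 equiv), AcOH, 10 → 20 °C; aq Na2S2O4 wash
Reagents that add atoms: bromine, BrBr
Why: Electrophilic aromatic substitution: C3' and C4' are each ortho to a hydroquinone hydroxyl, C5 of ring A is ortho to methoxy and para to silicon, and at C2 the electrophile attacks ipso and silicon leaves (bromodesilylation), so that bromine enters only where the placeholder stood. C6 of ring A is meta to methoxy and stays C–H, the ester blocks C6', and the reductive wash returns any quinone formed by oxidation.

Step 8
Reactants: 16 methyl 4,5-dibromo-2-(2,5-dibromo-4-methoxyphenoxy)-3,6-dihydroxybenzoate
Product: 17 4,5-dibromo-2-(2,5-dibromo-4-hydroxyphenoxy)-3,6-dihydroxybenzoic acid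
Conditions: BBr3 (8 equiv), CH2Cl2, −78 → 20 °C; H2O
Reagents that add atoms: none
Why: BBr3 complexes the ether and ester oxygens and bromide attacks the methyl groups (SN2 dealkylation), which cleaves the aryl methyl ether and, with excess reagent at 20 °C, the methyl ester of the boron-chelated salicylate regardless of crowding at its carbonyl. Aryl bromides and the diaryl ether are inert; if the 2,6-dioxygenated acid loses CO2 by protonation, the resulting C6'–H is brominated in step 9 all the same.

Step 9
Reactants: 17 4,5-dibromo-2-(2,5-dibromo-4-hydroxyphenoxy)-3,6-dihydroxybenzoic acid
Product: 18 2,3,5-tribromo-6-(2,3,5-tribromo-4-hydroxyphenoxy)benzene-1,4-diol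
Conditions: Br2 (2.1 equiv), AcOH, 20 °C; aq Na2S2O4 work-up
Reagents that add atoms: bromine, BrBr
Why: Ipso bromodecarboxylation of a salicylic-type acid: attack at C6', ortho to the C5' hydroxyl, gives a dienone that aromatises by loss of CO2, while the ring A phenol is brominated at its one free ortho position, C3. C6 of ring A, meta to the hydroxyl and deactivated by three bromines, should not react with the limited amount of reagent at 20 °C, and the dithionite wash returns any quinone to the hydroquinone.

## Compound list

1 | 2-bromo-4-methoxyphenol | COc1ccc(O)c(Br)c1 | starting material
2 | (2-bromo-4-methoxyphenoxy)trimethylsilane | COc1ccc(O[Si](C)(C)C)c(Br)c1 | intermediate (not isolated)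
3 | 4-methoxy-2-(trimethylsilyl)phenol | COc1ccc(O)c([Si](C)(C)C)c1 | intermediate
4 | trichloroethylene | ClC=C(Cl)Cl | starting material
5 | dichloroacetylene | ClC#CCl | intermediate (not isolated)
6 | (E)-1,2-dichlorovinyl 4-methoxy-2-(trimethylsilyl)phenyl ether | COc1ccc(O/C(Cl)=C\Cl)c([Si](C)(C)C)c1 | intermediate
7 | methyl chloroformate | COC(=O)Cl | starting material
8 | [2-(chloroethynyloxy)-5-methoxyphenyl]trimethylsilane | COc1ccc(OC#CCl)c([Si](C)(C)C)c1 | intermediate (not isolated)
9 | lithium 2-[4-methoxy-2-(trimethylsilyl)phenoxy]ethynide | [Li]C#COc1ccc(OC)cc1[Si](C)(C)C | intermediate (not isolated)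
10 | methyl 3-[4-methoxy-2-(trimethylsilyl)phenoxy]prop-2-ynoate | COC(=O)C#COc1ccc(OC)cc1[Si](C)(C)C | intermediate
11 | succinic anhydride | O=C1CCC(=O)O1 | starting material
12 | 2,5-bis(trimethylsilyloxy)furan | C[Si](C)(C)Oc1ccc(O[Si](C)(C)C)o1 | intermediate
13 | methyl 3-[4-methoxy-2-(trimethylsilyl)phenoxy]-1,4-bis(trimethylsilyloxy)-7-oxabicyclo[2.2.1]hepta-2,5-diene-2-carboxylate (racemic) | COC(=O)C1=C(Oc2ccc(OC)cc2[Si](C)(C)C)C3(O[Si](C)(C)C)C=CC1(O[Si](C)(C)C)O3 | intermediate (not isolated)
14 | methyl 2-[4-methoxy-2-(trimethylsilyl)phenoxy]-3,6-dioxocyclohexa-1,4-diene-1-carboxylate | COC(=O)C1=C(Oc2ccc(OC)cc2[Si](C)(C)C)C(=O)C=CC1=O | intermediate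
15 | methyl 3,6-dihydroxy-2-[4-methoxy-2-(trimethylsilyl)phenoxy]benzoate | COC(=O)c1c(O)ccc(O)c1Oc1ccc(OC)cc1[Si](C)(C)C | intermediate
16 | methyl 4,5-dibromo-2-(2,5-dibromo-4-methoxyphenoxy)-3,6-dihydroxybenzoate | COC(=O)c1c(O)c(Br)c(Br)c(O)c1Oc1cc(Br)c(OC)cc1Br | intermediate
17 | 4,5-dibromo-2-(2,5-dibromo-4-hydroxyphenoxy)-3,6-dihydroxybenzoic acid | OC(=O)c1c(O)c(Br)c(Br)c(O)c1Oc1cc(Br)c(O)cc1Br | intermediate
18 | 2,3,5-tribromo-6-(2,3,5-tribromo-4-hydroxyphenoxy)benzene-1,4-diol | Oc1c(Br)cc(Oc2c(O)c(Br)c(Br)c(O)c2Br)c(Br)c1Br | target

## Step count and least certain steps

Total step count: 9. Longest linear sequence: 8 steps (steps 1, 2, 3, 5, 6, 7, 8, 9); step 4 is a one-step side branch.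

**Step 5 (key step, proposed new method).** The cycloaddition may be too slow, because the aryloxy oxygen donates into the ynoate, so that thermal or adventitious hydrolytic desilylation of the diene wins. Alternatively the bridge may open in the reaction mixture, releasing the quinone, whose unsubstituted double bond would then take up a second equivalent of diene.

Fallback with known chemistry, setting out from diene 12 and phenol 3 and returning at quinone 14: the aryloxy group is taken off the dienophile and introduced after the ring is made. Methyl 3-bromoprop-2-ynoate F1 is prepared from methyl prop-2-ynoate with N-bromosuccinimide and AgNO3 (cat.) in acetone. It is an ordinary electron-poor acetylenic ester and a proven dienophile towards furans. With 12 it should give the bridged adduct methyl 3-bromo-1,4-bis(trimethylsilyloxy)-7-oxabicyclo[2.2.1]hepta-2,5-diene-2-carboxylate F2 and, after hydrolytic bridge opening, methyl 2-bromo-3,6-dioxocyclohexa-1,4-diene-1-carboxylate F3. In F3 the bromine sits on the quinone carbon that is β to a ring carbonyl and to the ester. Its replacement by the phenoxide of 3 (K2CO3, MeCN, 0 °C) is the standard addition–elimination of halo-quinones with phenols and gives 14. Ring B is still built from the same diene, but the push–pull dienophile is avoided.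

**Step 9.** Bromine may oxidise the fully substituted hydroquinone faster than it substitutes at C6'. In the resulting aryloxy-quinone the ring A phenoxide can be displaced, which would cleave the diaryl ether. Ipso attack para to the ring A hydroxyl would have the same effect.

Fallback, setting out from 17 and returning at 18: decarboxylation is separated from bromination. Heating 17 in aqueous HCl–dioxane under nitrogen should remove the carboxyl by ipso protonation, which is easy for a benzoic acid with oxygen on both ortho carbons. This gives 2,3-dibromo-5-(2,5-dibromo-4-hydroxyphenoxy)benzene-1,4-diol F4. Its two remaining activated C–H positions (C6' and ring A C3) are then brominated with exactly two equivalents of the mild tribromide salt (n-Bu4N)Br3 in CH2Cl2–MeOH at −20 °C, followed by a dithionite wash.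

**Step 7.** Oxidation of hydroquinone 15 by bromine may compete with substitution and use up reagent. Hydrogen bromide may also remove the silyl group by protonation before bromine replaces it, which would leave C2 as C–H.

Fallback, setting out from quinone 14 and returning at 16: ring B is brominated by addition instead of substitution, and step 6 is bypassed. Treatment of 14 with Br2 (3 equiv) in CHCl3–AcOH at 0 °C should exchange silicon for bromine at C2, brominate C5 of ring A, and add bromine across the C3'=C4' bond of the quinone. This gives racemic methyl trans-4,5-dibromo-2-(2,5-dibromo-4-methoxyphenoxy)-3,6-dioxocyclohex-1-ene-1-carboxylate F5. Acid (H2SO4 cat., AcOH) then enolises both ketones, the known isomerisation of quinone dibromides to 2,3-dibromohydroquinones, and gives 16. The hydroquinone never meets free bromine, and the arylsilane is substituted before any acid builds up.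

**Step 8.** Dealkylation may stop at the phenol: the methyl ester of the crowded, boron-chelated salicylate may survive BBr3.

Fallback, setting out from 16 and returning at 17: the two cleavages are separated. BBr3 at −78 → 0 °C is used only for the aryl methyl ether and gives methyl 4,5-dibromo-2-(2,5-dibromo-4-hydroxyphenoxy)-3,6-dihydroxybenzoate F6. The ester is then cleaved under nucleophilic, non-acidic conditions with LiI in pyridine at reflux under nitrogen (SN2 attack of iodide on the ester methyl). Acidification gives 17.

## Further compounds

F1 | step 5 | methyl 3-bromoprop-2-ynoate | COC(=O)C#CBr
F2 | step 5 | methyl 3-bromo-1,4-bis(trimethylsilyloxy)-7-oxabicyclo[2.2.1]hepta-2,5-diene-2-carboxylate (racemic) | COC(=O)C1=C(Br)C3(O[Si](C)(C)C)C=CC1(O[Si](C)(C)C)O3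
F3 | step 5 | methyl 2-bromo-3,6-dioxocyclohexa-1,4-diene-1-carboxylate | COC(=O)C1=C(Br)C(=O)C=CC1=O
F4 | step 9 | 2,3-dibromo-5-(2,5-dibromo-4-hydroxyphenoxy)benzene-1,4-diol | Oc1cc(Oc2cc(Br)c(O)cc2Br)c(O)c(Br)c1Br
F5 | step 7 | methyl trans-4,5-dibromo-2-(2,5-dibromo-4-methoxyphenoxy)-3,6-dioxocyclohex-1-ene-1-carboxylate (racemic, one enantiomer drawn) | COC(=O)C1=C(Oc2cc(Br)c(OC)cc2Br)C(=O)[C@@H](Br)[C@H](Br)C1=O
F6 | step 8 | methyl 4,5-dibromo-2-(2,5-dibromo-4-hydroxyphenoxy)-3,6-dihydroxybenzoate | COC(=O)c1c(O)c(Br)c(Br)c(O)c1Oc1cc(Br)c(O)cc1Br
A1 | alternative 1 | 4-(3,4,6-tribromo-2,5-dimethoxyphenoxy)cyclohex-2-en-1-one (racemic) | O=C1C=CC(Oc2c(OC)c(Br)c(Br)c(OC)c2Br)CC1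
A2 | alternative 1 | 2-(3,4,6-tribromo-2,5-dimethoxyphenoxy)acetaldehyde | O=CCOc1c(OC)c(Br)c(Br)c(OC)c1Br
A3 | alternative 1 | but-3-en-2-one | CC(=O)C=C
A4 | alternative 2 | 4-(2,5-dimethoxyphenoxy)-2-(trimethylsilyl)phenol | COc1ccc(OC)c(Oc2ccc(O)c([Si](C)(C)C)c2)c1
A5 | alternative 2 | pentacarbonyl[(2,5-dimethoxyphenoxy)(ethenyl)carbene]chromium, (CO)5Cr=C(OAr)CH=CH2 | C=CC(Oc1cc(OC)ccc1OC)=[Cr](=C=O)(=C=O)(=C=O)(=C=O)=C=O
A6 | alternative 2 | ethynyltrimethylsilane | C#C[Si](C)(C)C
A7 | alternative 3 | 2-(4-methoxyphenoxy)benzene-1,4-diol | COc1ccc(Oc2cc(O)ccc2O)cc1
A8 | alternative 3 | 4-ethenyl-4-hydroxy-3-(4-methoxyphenoxy)cyclobut-2-en-1-one (racemic) | C=CC1(O)C(Oc2ccc(OC)cc2)=CC1=O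
A9 | alternative 3 | 3-(4-methoxyphenoxy)cyclobut-3-ene-1,2-dione | O=C1C=C(Oc2ccc(OC)cc2)C1=O
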